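**Retrosynthetic overview**
1. The strategy rests on ring B (the benzene ring of the 2H-chromene): C7 carries OH and the adjacent C8 carries acetyl, with C8 next to the oxygen-bearing C8a. Both groups are installed at once by opening a C7–C8 aryne with acetic acid (C7–O and C8–C(acetyl) bonds).
2. Last disconnection: the CH2 bridge between C6 of ring B and C6 of ring A, cut to a ring B Mannich base (ortho-quinone methide precursor) and propionylfilicinic acid (ring A, from gem-dimethylation of 1-(2,4,6-trihydroxyphenyl)propan-1-one).
3. The aryne precursor, the 8-trimethylsilyl 7-triflate, comes from the 8-bromo-7-chromenol by O-silylation, bromine–lithium exchange with O-to-C silyl shift, and triflation.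
4. The pyran ring C is annulated onto 2-bromo-5-methoxyresorcinol with 3-methylbut-2-enal; the bromine, placed by directed lithiation of the bis-MOM ether, blocks the carbon between the hydroxyls and marks the later silyl site.
5. Ring order: ring B is bought, ring C closes in step 4, ring A is dearomatised (not closed) in step 10; the key step and the final coupling close no ring.

Key step: step 7

Remark: the target has no stereocentre; ring A is drawn as one enol tautomer of a β-triketone and the synthetic material is expected to equilibrate to the same tautomeric set. Compounds 1, 6, 13 and 18 are taken as commercial.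

Step 1
Reactants: 1 5-methoxyresorcinol (5-methoxybenzene-1,3-diol)
Product: 2 1-methoxy-3,5-bis(methoxymethoxy)benzene
Conditions: NaH (2.4 equiv), MOMCl (2.4 equiv), DMF, 0 °C → rt
Reagents that add atoms: chloromethyl methyl ether (MOMCl), COCCl
Why: Williamson-type O-alkylation of both phenoxides gives the bis-acetal, which protects the phenols and supplies two chelating directing groups for the next step.

Step 2
Reactants: 2 1-methoxy-3,5-bis(methoxymethoxy)benzene
Product: 4 2-bromo-5-methoxy-1,3-bis(methoxymethoxy)benzene, via C2 aryllithium 3 (not isolated)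
Conditions: n-BuLi (1.2 equiv), TMEDA (1.2 equiv), THF, 0 °C, 1 h; then BrCH2CH2Br, −78 °C → rt
Reagents that add atoms: 1,2-dibromoethane, BrCCBr
Why: Directed ortho-metalation should occur at C2, flanked by two chelating OMOM groups, in preference to C4/C6 (one OMOM and the weaker OMe director), and the aryllithium is brominated by bromine transfer from 1,2-dibromoethane.

Step 3
Reactants: 4 2-bromo-5-methoxy-1,3-bis(methoxymethoxy)benzene
Product: 5 2-bromo-5-methoxybenzene-1,3-diol
Conditions: HCl (3 M, aq.), MeOH, 40 °C
Reagents that add atoms: none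
Why: Acid-catalysed acetal exchange with methanol (MOM cleavage) frees both phenols, while the aryl bromide and the aryl methyl ether are inert to dilute acid.

Step 4
Reactants: 5 2-bromo-5-methoxybenzene-1,3-diol; 6 3-methylbut-2-enal
Product: 8 8-bromo-5-methoxy-2,2-dimethyl-2H-chromen-7-ol, via dienone condensation product 7 (not isolated)
Conditions: 6 (1.1 equiv, slow addition), ethylenediammonium diacetate (20 mol %), toluene, 110 °C
Reagents that add atoms: none
Why: Amine-salt-catalysed formal [3+3] chromene annulation (Knoevenagel-type condensation at a free carbon ortho to OH, then oxa-6π electrocyclisation); bromine blocks the carbon between the hydroxyls and the two remaining sites are equivalent, so only the 5-methoxy-7-hydroxy-8-bromo isomer can form, and limiting the enal should hold the reaction at mono-annulation.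

Step 5
Reactants: 8 8-bromo-5-methoxy-2,2-dimethyl-2H-chromen-7-ol
Product: 9 [(8-bromo-5-methoxy-2,2-dimethyl-2H-chromen-7-yl)oxy]trimethylsilane
Conditions: HMDS (1.5 equiv), THF, 70 °C; evaporate, use crude
Reagents that add atoms: hexamethyldisilazane, C[Si](C)(C)N[Si](C)(C)C
Why: O-silylation of the phenol with HMDS gives only ammonia as by-product, so the moisture-sensitive silyl ether can be carried on without purification.

Step 6
Reactants: 9 [(8-bromo-5-methoxy-2,2-dimethyl-2H-chromen-7-yl)oxy]trimethylsilane
Product: 12 5-methoxy-2,2-dimethyl-8-(trimethylsilyl)-2H-chromen-7-yl trifluoromethanesulfonate, via 8-lithio silyl ether 10 (not isolated), via lithium 8-silyl-7-phenoxide 11 (not isolated)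
Conditions: n-BuLi (1.1 equiv), THF, −78 °C, 30 min; Tf2O (1.2 equiv), −78 → 0 °C
Reagents that add atoms: trifluoromethanesulfonic anhydride, O=S(=O)(OS(=O)(=O)C(F)(F)F)C(F)(F)F
Why: Bromine–lithium exchange followed by a 1,3 O-to-C silyl shift (retro-Brook rearrangement) puts the silyl group on C8 and releases the C7 phenoxide, which is trapped as the triflate; this is the standard entry to ortho-silylaryl triflates from ortho-bromophenols.

Step 7
Reactants: 12 5-methoxy-2,2-dimethyl-8-(trimethylsilyl)-2H-chromen-7-yl trifluoromethanesulfonate; 13 acetic acid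
Product: 15 1-(7-hydroxy-5-methoxy-2,2-dimethyl-2H-chromen-8-yl)ethanone, via chromene 7,8-aryne 14 (not isolated)
Conditions: AcOH (1.2 equiv), CsF (4 equiv), THF, sealed tube, 125 °C; aq. NH4Cl work-up
Reagents that add atoms: none
Why: Fluoride attacks silicon and the incipient C8 carbanion expels triflate from C7, giving the 7,8-aryne 14. Because O1 on C8a makes this a 3-alkoxyaryne, acetate oxygen should add at the distal carbon C7 so that the negative charge develops at C8, where the adjacent C8a–O bond stabilises it inductively. The C8 anion then attacks the carbonyl of the ester on O7 through a four-membered alkoxide that opens to the 8-acetyl-7-phenoxide, protonated on work-up; this is the known fluoride-induced insertion of arynes from ortho-silylaryl triflates into the C–O bond of carboxylic acids, which gives ortho-hydroxyaryl ketones. No ring is closed and no stereocentre is formed. The step needs regioselective addition across the aryne, secured by the C8a oxygen, and acyl transfer faster than protonation of the aryl anion, favoured by the high temperature, the small excess of acid buffered by CsF and the intramolecular nature of the transfer; the hydrogen-bonded ortho-acyl phenol product should be a poor aryne trap.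

Step 8
Reactants: 15 1-(7-hydroxy-5-methoxy-2,2-dimethyl-2H-chromen-8-yl)ethanone
Product: 16 1-(5,7-dihydroxy-2,2-dimethyl-2H-chromen-8-yl)ethanone
Conditions: NaSEt (5 equiv), DMF, 130 °C; aq. HCl work-up
Reagents that add atoms: none
Why: SN2 O-demethylation by thiolate; the C5 oxygen is para to the C8 acetyl group, so the leaving phenoxide is a vinylogous carboxylate, and the non-acidic, non-electrophilic reagent should leave the pyran alkene untouched.

Step 9
Reactants: 16 1-(5,7-dihydroxy-2,2-dimethyl-2H-chromen-8-yl)ethanone
Product: 17 1-{6-[(dimethylamino)methyl]-5,7-dihydroxy-2,2-dimethyl-2H-chromen-8-yl}ethanone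
Conditions: dimethylmethylideneammonium iodide (1.1 equiv), CH2Cl2, rt; aq. NaHCO3 work-up, use crude
Reagents that add atoms: dimethylmethylideneammonium iodide (Eschenmoser's salt), C[N+](C)=C.[I-]
Why: Mannich reaction (electrophilic aromatic aminomethylation) at C6, the only unsubstituted carbon of ring B and flanked by two hydroxyls, so no regiochemical question arises.

Step 10
Reactants: 18 1-(2,4,6-trihydroxyphenyl)propan-1-one
Product: 19 3,5-dihydroxy-4,4-dimethyl-2-propanoylcyclohexa-2,5-dien-1-one (propionylfilicinic acid)
Conditions: NaOMe (4 equiv), MeI (2.2 equiv), MeOH, 0 °C → rt; acidify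
Reagents that add atoms: iodomethane, CI
Why: Base-mediated dearomative C-methylation of an acylphloroglucinol, in which the second methyl group enters at the carbon already methylated to give the acylfilicinic acid; limiting MeI to about two equivalents should keep the geminal product dominant over under- and over-methylated material, which is separated.

Step 11
Reactants: 17 1-{6-[(dimethylamino)methyl]-5,7-dihydroxy-2,2-dimethyl-2H-chromen-8-yl}ethanone; 19 3,5-dihydroxy-4,4-dimethyl-2-propanoylcyclohexa-2,5-dien-1-one
Product: 21 2-[(8-acetyl-5,7-dihydroxy-2,2-dimethyl-2H-chromen-6-yl)methyl]-3,5-dihydroxy-4,4-dimethyl-6-propanoylcyclohexa-2,5-dien-1-one (target), via ortho-quinone methide 20 (not isolated)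
Conditions: 19 (1.5 equiv), toluene, 100 °C, N2 sweep
Reagents that add atoms: none
Why: Thermal loss of dimethylamine from the ortho-hydroxybenzylamine (assisted by protonation by the acidic triketone) gives the ortho-quinone methide, which is trapped by Michael addition of C6 of 19, its only C–H nucleophilic site, and tautomerisation restores the aromatic ring B.

**Compound list**
1 | 5-methoxyresorcinol (5-methoxybenzene-1,3-diol) | COc1cc(O)cc(O)c1 | starting material
2 | 1-methoxy-3,5-bis(methoxymethoxy)benzene | COCOc1cc(OC)cc(OCOC)c1 | intermediate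
3 | [4-methoxy-2,6-bis(methoxymethoxy)phenyl]lithium | [Li]c1c(OCOC)cc(OC)cc1OCOC | intermediate
4 | 2-bromo-5-methoxy-1,3-bis(methoxymethoxy)benzene | COCOc1cc(OC)cc(OCOC)c1Br | intermediate
5 | 2-bromo-5-methoxybenzene-1,3-diol | COc1cc(O)c(Br)c(O)c1 | intermediate
6 | 3-methylbut-2-enal | CC(C)=CC=O | starting material
7 | 2-bromo-3-hydroxy-5-methoxy-6-(3-methylbut-2-en-1-ylidene)cyclohexa-2,4-dien-1-one | O=C1C(Br)=C(O)C=C(OC)C1=CC=C(C)C | intermediate
8 | 8-bromo-5-methoxy-2,2-dimethyl-2H-chromen-7-ol | COc1cc(O)c(Br)c2OC(C)(C)C=Cc12 | intermediate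
9 | [(8-bromo-5-methoxy-2,2-dimethyl-2H-chromen-7-yl)oxy]trimethylsilane | COc1cc(O[Si](C)(C)C)c(Br)c2OC(C)(C)C=Cc12 | intermediate
10 | [5-methoxy-2,2-dimethyl-7-(trimethylsilyloxy)-2H-chromen-8-yl]lithium | COc1cc(O[Si](C)(C)C)c([Li])c2OC(C)(C)C=Cc12 | intermediate
11 | lithium 5-methoxy-2,2-dimethyl-8-(trimethylsilyl)-2H-chromen-7-olate | COc1cc([O-])c([Si](C)(C)C)c2OC(C)(C)C=Cc12.[Li+] | intermediate
12 | 5-methoxy-2,2-dimethyl-8-(trimethylsilyl)-2H-chromen-7-yl trifluoromethanesulfonate | COc1cc(OS(=O)(=O)C(F)(F)F)c([Si](C)(C)C)c2OC(C)(C)C=Cc12 | intermediate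
13 | acetic acid | CC(=O)O | starting material
14 | 5-methoxy-2,2-dimethyl-7,8-didehydro-2H-chromene (7,8-aryne) | COC1=CC#CC2=C1C=CC(C)(C)O2 | intermediate
15 | 1-(7-hydroxy-5-methoxy-2,2-dimethyl-2H-chromen-8-yl)ethanone | CC(=O)c1c(O)cc(OC)c2C=CC(C)(C)Oc12 | intermediate
16 | 1-(5,7-dihydroxy-2,2-dimethyl-2H-chromen-8-yl)ethanone | CC(=O)c1c(O)cc(O)c2C=CC(C)(C)Oc12 | intermediate
17 | 1-{6-[(dimethylamino)methyl]-5,7-dihydroxy-2,2-dimethyl-2H-chromen-8-yl}ethanone | CC(=O)c1c(O)c(CN(C)C)c(O)c2C=CC(C)(C)Oc12 | intermediate
18 | 1-(2,4,6-trihydroxyphenyl)propan-1-one | CCC(=O)c1c(O)cc(O)cc1O | starting material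
19 | 3,5-dihydroxy-4,4-dimethyl-2-propanoylcyclohexa-2,5-dien-1-one (propionylfilicinic acid) | CCC(=O)C1=C(O)C(C)(C)C(O)=CC1=O | intermediate
20 | 8-acetyl-5-hydroxy-2,2-dimethyl-6-methylidene-2H-chromen-7(6H)-one (ortho-quinone methide) | C=C1C(=O)C(C(C)=O)=C2OC(C)(C)C=CC2=C1O | intermediate
21 | 2-[(8-acetyl-5,7-dihydroxy-2,2-dimethyl-2H-chromen-6-yl)methyl]-3,5-dihydroxy-4,4-dimethyl-6-propanoylcyclohexa-2,5-dien-1-one | CCC(=O)C1=C(O)C(C)(C)C(O)=C(Cc2c(O)c3c(c(C(C)=O)c2O)OC(C)(C)C=C3)C1=O | target

**Step count**
Total: 11 steps. Longest linear sequence: 10 steps (steps 1–9 and 11, from compound 1); ring A is made in one step (step 10).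

**Steps most likely to fail**

Step 7 (aryne insertion). The C8 aryl anion may be protonated before it reaches the ester carbonyl, which would leave the oxygen acetylated without the C8–C bond. The aryne may also be consumed by the product phenoxide or by the pyran alkene. The fallback avoids the aryne and sets out from bromophenol 8. O7 is protected with NaH and MOMCl in DMF to give 8-bromo-5-methoxy-7-(methoxymethoxy)-2,2-dimethyl-2H-chromene F1. Bromine–lithium exchange with n-BuLi in THF at −78 °C gives [5-methoxy-7-(methoxymethoxy)-2,2-dimethyl-2H-chromen-8-yl]lithium F2, held by chelation to the OMOM group and not isolated. Acylation with N-methoxy-N-methylacetamide gives 1-[5-methoxy-7-(methoxymethoxy)-2,2-dimethyl-2H-chromen-8-yl]ethanone F3. Brief treatment with dilute HCl in MeOH at room temperature removes the MOM group ortho to the carbonyl, and the route is rejoined at 15.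

Step 11 (methylene-bridge coupling). Formation of the ortho-quinone methide is reversible, and ipso attack with loss of the CH2 unit can scramble the partners into symmetrical methylene-bis dimers; O-alkylation of the triketone may also compete. The fallback sets out from 16 and forms the bridge carbon at the aldehyde oxidation level, so that it stays bound to ring B throughout. Vilsmeier–Haack formylation (POCl3, DMF, MeCN, 0 °C → rt, aqueous hydrolysis) at C6 should give 8-acetyl-5,7-dihydroxy-2,2-dimethyl-2H-chromene-6-carbaldehyde F5. A three-component reductive alkylation with 19, diethyl 2,6-dimethyl-1,4-dihydropyridine-3,5-dicarboxylate (Hantzsch ester) and catalytic L-proline in CH2Cl2 at room temperature then follows. Knoevenagel condensation gives 2-[(8-acetyl-5,7-dihydroxy-2,2-dimethyl-2H-chromen-6-yl)methylidene]-5-hydroxy-6,6-dimethyl-4-propanoylcyclohex-4-ene-1,3-dione F6 (not isolated), which is reduced in the flask by hydride transfer, and the route is rejoined at 21.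

Step 8 (O-demethylation). Under the reaction conditions the substrate is the C7 phenoxide, so SN2 attack on the C5 methyl group may be slow, and the temperatures needed to force it may open or degrade the pyran ring. The fallback sets out from 15 and makes the substrate neutral. NaH and MOMCl in DMF convert 15 into 1-[5-methoxy-7-(methoxymethoxy)-2,2-dimethyl-2H-chromen-8-yl]ethanone F3, the same ether that the fallback to step 7 passes through, so the two detours can be merged. NaSEt in DMF at about 100 °C should then demethylate this para-acyl anisole to 1-[5-hydroxy-7-(methoxymethoxy)-2,2-dimethyl-2H-chromen-8-yl]ethanone F4. Dilute HCl in MeOH at room temperature removes the MOM group, and the route is rejoined at 16.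

**Further compounds**
F1 | step 7 | 8-bromo-5-methoxy-7-(methoxymethoxy)-2,2-dimethyl-2H-chromene | COCOc1cc(OC)c2C=CC(C)(C)Oc2c1Br
F2 | step 7 | [5-methoxy-7-(methoxymethoxy)-2,2-dimethyl-2H-chromen-8-yl]lithium | COCOc1cc(OC)c2C=CC(C)(C)Oc2c1[Li]
F3 | step 7 | 1-[5-methoxy-7-(methoxymethoxy)-2,2-dimethyl-2H-chromen-8-yl]ethanone | CC(=O)c1c(OCOC)cc(OC)c2C=CC(C)(C)Oc12
F4 | step 8 | 1-[5-hydroxy-7-(methoxymethoxy)-2,2-dimethyl-2H-chromen-8-yl]ethanone | CC(=O)c1c(OCOC)cc(O)c2C=CC(C)(C)Oc12
F5 | step 11 | 8-acetyl-5,7-dihydroxy-2,2-dimethyl-2H-chromene-6-carbaldehyde | CC(=O)c1c(O)c(C=O)c(O)c2C=CC(C)(C)Oc12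
F6 | step 11 | 2-[(8-acetyl-5,7-dihydroxy-2,2-dimethyl-2H-chromen-6-yl)methylidene]-5-hydroxy-6,6-dimethyl-4-propanoylcyclohex-4-ene-1,3-dione | CCC(=O)C1=C(O)C(C)(C)C(=O)C(=Cc2c(O)c3C=CC(C)(C)Oc3c(C(C)=O)c2O)C1=O
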